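Start from a one-step world in which Q turns Z into G and D into X. If Q took both hands alike, G and X would grow equally and the excess, read here as (G − X)/(G + X), would be zero; that is the zero of the scale.

| setting | Saturday's | Thursday's | zeta | theta | alpha | epsilon | eta | delta |
|---|---|---|---|---|---|---|---|---|
| Z | 0.14 M | 0.22 M | 0.10 M | 0.10 M | 0.10 M | 0.10 M | 0.10 M | 0.10 M |
| D | 0.14 M | 0.22 M | 0.10 M | 0.10 M | 0.10 M | 0.10 M | 0.10 M | 0.10 M |
| J | 3.3 mM (held) | 3.3 mM (held) | 3.3 mM (held) | 3.3 mM (held) | 3.3 mM (held) | 3.3 mM (held) | 3.3 mM (held) | 3.3 mM (held) |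
| temperature | −26 °C | 4 °C | −20 °C | −15 °C | 15 °C | −30 °C | −40 °C | 0 °C |
| remark | run made earlier | run made earlier |  |  |  |  |  |  |
| time |  |  | 12 min | 12 min | 12 min | 12 min | 12 min | 12 min |

Saturday's run (percent of the Z and D together charged)

| time / min | G / % | X / % | Z / % |
|---|---|---|---|
| 3.00 | 2.4 | 0.7 | 46.7 |
| 5.00 | 4.3 | 0.8 | 45.4 |
| 8.00 | 6.5 | 1.9 | 42.9 |
| 10.0 | 8.1 | 2.6 | 40.6 |
| 15.0 | 12.7 | 4.0 | 37.0 |
| 20.0 | 15.3 | 5.5 | 33.0 |
| 40.0 | 26.9 | 10.3 | 21.0 |

Thursday's run (percent of the Z and D together charged)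

| time / min | G / % | X / % | Z / % |
|---|---|---|---|
| 0.833 | 1.0 | 0.5 | 46.7 |
| 1.33 | 1.3 | 0.6 | 44.5 |
| 2.00 | 2.1 | 0.8 | 43.1 |
| 2.50 | 2.8 | 1.3 | 41.9 |
| 4.00 | 4.6 | 2.1 | 39.5 |
| 6.00 | 7.0 | 2.9 | 37.5 |
| 10.0 | 10.9 | 4.3 | 34.4 |

- Q is single-handed; Z and D are mirror images of each other, charged as a racemate, each of them at the stated concentration
- at the start none of Q is dissolved
- candidate steps: D <-> E; Q + D -> X; Q + Z -> G; Q <-> L; J <-> Q; Z <-> E
- the handed part of Q does not stay in what it makes, so the products of the two hands are mirror images too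

1. the flasks put in order of excess of G over X, best first, at 12 min (zeta / theta / alpha / epsilon / eta / delta)
2. the excess of G over X of the flask you put first, at 12 min
3. the excess of G over X of the flask you put last, at 12 min

Both steps draw on the same Q, so cQ cancels from their ratio, and G grows against X as s·cZ/cD. Take the selectivity factor s as the rate constant of Q with Z over that of Q with D. While cZ stays near cD, G/X reads s, and the excess is s minus one over s plus one.

Rank the clocks, my own reckoning. In Saturday's run G stands at 2.4 % by 3.00 min, so Q is on hand early. In that run the readings give Z a half-life of about 32.1 min. The leak of Z through E in Saturday's run, read from Z + G, has a half-life near 660 min, far slower. In Thursday's run the order swaps: the leak takes 12.6 min and Z takes 20.8 min.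

Read s off G/X at like conversion, each reading carrying a standard deviation of 0.3 percentage points: Saturday's at 15.0 min gives a reading of s = 3.17, an excess of 52.1 %. Thursday's at 10.0 min gives 2.53, an excess of 43.4 %. A straight line through these in temperature puts the coldest flask first, eta at 56.1 % and alpha last at 40.2 %.

The forecast gives eta > epsilon > zeta > theta > delta > alpha, with 56 % and 38 %: “Coldest is best.” Its low value stands below mine.

The flasks give eta > epsilon > zeta > theta > delta > alpha, with 59.4 % and 34.9 %.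

    D ⇌ E (K = 0.390, k = 9.63 × 10⁻⁴ /s, Ea = 76.0 kJ/mol, ΔH = −39.0 kJ/mol)
    Q + D → X (k = 0.571 /M/s, Ea = 54.0 kJ/mol)
    Q + Z → G (k = 1.47 /M/s, Ea = 48.0 kJ/mol)
    Q ⇌ L (K = 13.0, k = 0.00149 /s, Ea = 80.0 kJ/mol, ΔH = −3.00 kJ/mol)
    J ⇌ Q, rate k5*(csat - [Q]) (kL = 0.0383 /s)
    Z ⇌ E (K = 0.390, k = 9.63 × 10⁻⁴ /s, Ea = 76.0 kJ/mol, ΔH = −39.0 kJ/mol)
    (constants at 0 °C)

Against my line, eta stands higher and alpha lower, and the order is the forecast's; the loss of Q to L makes no difference to alpha's excess. Carry s to the repeat of alpha at 40 °C: the line from 3.17 and 2.53 gives 33.0 %, and that flask holds 29.2 %. Eta has not come to rest: at ten times the time it still holds Z 20.9 % and D 39.7 %, and its excess falls to 50.4 %. Alpha then holds Z 0 % and D 0 %, with its excess at 29.6 %.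

All runs are calculated with made-up constants; noise was put on by code.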